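**Retrosynthetic overview** (numbering: veratryl ring C1–C6, carbinol C7, C8, methyl C9; second ring C1′–C6′ with the ether oxygen O4′ on C4′, side chain C7′=C8′–C9′)
1. Cut C1–C7 (veratryl ring carbon to carbinol carbon). This gives a 3,4-dimethoxyphenyltitanium donor (from 4-bromoveratrole) and the C7 methyl ester of a C8-defined diester. The same flask also takes the C9′ enoate to the allylic alcohol, so the key step ends at the target without protecting groups.
2. Enabling feature: C7 and C9′ are both alcohol-level carbons that can be carried as methyl esters of different character. C9′ is conjugated through C7′=C8′ with the 2,6-dimethoxyphenoxy ring, so its hydride adduct collapses and is reduced on. C7 is flanked by the C8–O4′ aryl ether, so its hydride adduct persists as a masked aldehyde, and the low σ*(C8–O4′) then steers the aryl group to the 7R,8S pair.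
3. Cut C8–O4′: methyl sinapate plus methyl (R)-lactate by Mitsunobu inversion. Methyl sinapate comes from sinapic acid.
4. No ring is formed, since both benzene rings are bought. C7 is always the electrophile, because a carbanion or metal at C7 would expel the β-aryloxide.

Key step: step 3

**Step 1**
Reactants: 1 sinapic acid
Product: 2 methyl sinapate [methyl (E)-3-(4-hydroxy-3,5-dimethoxyphenyl)prop-2-enoate]
Conditions: MeOH, H2SO4 (cat.), reflux
Reagents that add atoms: methanol, CO
Why: Fischer esterification in excess methanol should drive the acid to the methyl ester while the hindered phenol and the E-alkene stay untouched; no stereocentre is formed.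

**Step 2**
Reactants: 2 methyl sinapate; 3 methyl (R)-lactate
Product: 4 methyl (2S)-2-{2,6-dimethoxy-4-[(1E)-3-methoxy-3-oxoprop-1-en-1-yl]phenoxy}propanoate
Conditions: PPh3, DIAD, THF, 0 °C → rt
Reagents that add atoms: none
Why: Mitsunobu reaction in which the phenol O4′–H (acidified by the para enoate) displaces the oxyphosphonium-activated secondary hydroxyl of the α-hydroxy ester by SN2, so the R centre of the lactate is inverted to the 8S aryl ether, the adjacent ester carbonyl favouring SN2 and suppressing ionisation.

**Step 3**
Reactants: 4 diester from step 2; 5 4-bromoveratrole (4-bromo-1,2-dimethoxybenzene)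
Product: 10 (1R,2S)-1-(3,4-dimethoxyphenyl)-2-{4-[(1E)-3-hydroxyprop-1-en-1-yl]-2,6-dimethoxyphenoxy}propan-1-ol (target), via aryllithium 6 (not isolated), via aryltitanium triisopropoxide 7 (not isolated), via bis-aluminium hemiacetal 8 (not isolated), via aldehyde 9 (not isolated)
Conditions: flask A: 5 (3 equiv), n-BuLi, THF, −78 °C, then ClTi(Oi-Pr)3, −78 → −30 °C; flask B: 4, DIBAL-H (3.0 equiv), CH2Cl2, −78 °C; A into B, −78 → 0 °C; aq. Rochelle salt
Reagents that add atoms: none
Why: DIBAL-H delivers three hydrides to 4: the adduct of the C9′ enoate, pushed by the electron-rich ring through C7′=C8′, collapses even at −78 °C and is reduced on to the allylic aluminium alkoxide, whereas the adduct at C7, held back from losing methoxide by the inductively withdrawing α-aryloxy group, persists as the aluminium hemiacetal 8, so both oxygenated termini are adjusted and masked in situ. On warming, 8 releases aldehyde 9 only in the presence of the weakly basic aryltitanium 7, which adds to the C7 carbonyl and forms the C1–C7 bond before C8 can epimerise. The closest known reaction types are the tandem DIBAL-H reduction–organometallic addition of α-alkoxy and α-amino esters and the non-chelation-controlled addition of RTi(Oi-Pr)3 reagents to α-alkoxy aldehydes; no ring is closed. The new C7 stereocentre is controlled by C8 through a polar Felkin–Anh transition state in which the C8–O4′ bond stands perpendicular to the carbonyl plane and anti to the incoming aryl group, C9H3 sits next to the carbonyl oxygen and C8–H lies on the approach path, so the Re face of C7 is attacked and the 7R,8S (erythro) isomer should result. The selectivity needed is non-chelation over chelation, and it is secured by the low Lewis acidity of the Ti(Oi-Pr)3 centre, by the poor donor ability of the aryl ether oxygen O4′ crowded by two methoxy groups, and by the magnesium-free origin of 7. Chemoselectivity is secured because, after the hydride stage, the masked C7 aldehyde is the only electrophile left, so excess 7 is harmless.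

**Compound list**
1 | sinapic acid, (E)-3-(4-hydroxy-3,5-dimethoxyphenyl)prop-2-enoic acid | COc1cc(/C=C/C(=O)O)cc(OC)c1O | starting material
2 | methyl sinapate | COC(=O)/C=C/c1cc(OC)c(O)c(OC)c1 | intermediate
3 | methyl (R)-lactate | C[C@@H](O)C(=O)OC | starting material
4 | methyl (2S)-2-{2,6-dimethoxy-4-[(1E)-3-methoxy-3-oxoprop-1-en-1-yl]phenoxy}propanoate | COC(=O)[C@H](C)Oc1c(OC)cc(/C=C/C(=O)OC)cc1OC | intermediate
5 | 4-bromoveratrole | COc1ccc(Br)cc1OC | starting material
6 | (3,4-dimethoxyphenyl)lithium | COc1ccc([Li])cc1OC | intermediate
7 | (3,4-dimethoxyphenyl)titanium triisopropoxide | COc1ccc([Ti](OC(C)C)(OC(C)C)OC(C)C)cc1OC | intermediate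
8 | bis(diisobutylaluminium) species: C7 methyl hemiacetal O–Al(i-Bu)2 (both C7 epimers), C9′ allylic O–Al(i-Bu)2, 8S | COC(O[Al](CC(C)C)CC(C)C)[C@H](C)Oc1c(OC)cc(/C=C/CO[Al](CC(C)C)CC(C)C)cc1OC | intermediate
9 | (2S)-2-aryloxypropanal carrying the C9′ O–Al(i-Bu)2 alkoxide | O=C[C@H](C)Oc1c(OC)cc(/C=C/CO[Al](CC(C)C)CC(C)C)cc1OC | intermediate
10 | (1R,2S)-1-(3,4-dimethoxyphenyl)-2-{4-[(1E)-3-hydroxyprop-1-en-1-yl]-2,6-dimethoxyphenoxy}propan-1-ol | COc1ccc([C@@H](O)[C@H](C)Oc2c(OC)cc(/C=C/CO)cc2OC)cc1OC | target

Total step count: 3. Longest linear sequence: 3 (1 → 2 → 4 → 10).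

**Steps most likely to fail**

1. **Step 3.**
   - What may go wrong:
     - Surplus or unevenly delivered hydride may carry the C7 hemiacetal on to the primary alcohol.
     - The hemiacetal may collapse before the aryl donor is present.
     - Alkyl–alkoxide exchange between aluminium and titanium may consume the aryl donor.
     - Coordination of O4′ and a flanking methoxy oxygen to lithium or aluminium may open a chelate pathway and erode facial selectivity.
   - Fallback (sets out from 2, 3 and 5, returns at 10): C7 is taken to the ketone level and the stereocentre is set by hydride instead of by the aryl group. Compound 3 is converted with MeNH(OMe)·HCl/i-PrMgCl into the Weinreb amide (R)-2-hydroxy-N-methoxy-N-methylpropanamide F1. This is joined to 2 by Mitsunobu inversion to give the (S)-aryloxy Weinreb amide F2. (3,4-Dimethoxyphenyl)magnesium bromide F3, made from 5 and magnesium, then forms the same C1–C7 bond by acylation. The chelated tetrahedral adduct stops at mono-addition and the deactivated enoate stays behind, giving the (S)-α-aryloxy ketone F4. Zn(BH4)2 in Et2O reduces F4 through the five-membered zinc chelate of the ketone oxygen and O4′, with hydride arriving from the C8–H side, which should give the erythro (7R,8S) hydroxy enoate F5. DIBAL-H (CH2Cl2, −78 °C) then reduces the enoate to 10.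

2. **Step 2.**
   - What may go wrong: slow capture of the oxyphosphonium ion by the doubly ortho-substituted phenoxide, so that alkylation of the hydrazide anion or elimination to acrylate competes and inversion is incomplete.
   - Fallback (sets out from 3, returns at 4): the electrophile is activated beforehand. Compound 3 is treated with Tf2O/2,6-lutidine to give methyl (R)-2-(trifluoromethylsulfonyloxy)propanoate F6. The potassium phenoxide of 2 (K2CO3, MeCN, 0 °C) displaces the triflate by SN2 with inversion to give 4.

3. **Step 1.**
   - What may go wrong: acid-promoted oligomerisation or methanol addition across the electron-rich p-hydroxycinnamate, and air oxidation of the phenol during prolonged reflux.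
   - Fallback (sets out from 1, returns at 2): the O–CH3 bond is formed instead of the acyl C–O bond, by alkylating the carboxylate alone with MeI/KHCO3 in DMF at rt. The weak base leaves the phenol protonated. New compounds on this path: none F0.

**Further compounds**
F1 | step 3 | (R)-2-hydroxy-N-methoxy-N-methylpropanamide | C[C@@H](O)C(=O)N(C)OC
F2 | step 3 | methyl (E)-3-(3,5-dimethoxy-4-{[(2S)-1-[methoxy(methyl)amino]-1-oxopropan-2-yl]oxy}phenyl)prop-2-enoate | CON(C)C(=O)[C@H](C)Oc1c(OC)cc(/C=C/C(=O)OC)cc1OC
F3 | step 3 | (3,4-dimethoxyphenyl)magnesium bromide | COc1ccc([Mg]Br)cc1OC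
F4 | step 3 | methyl (E)-3-(4-{[(2S)-1-(3,4-dimethoxyphenyl)-1-oxopropan-2-yl]oxy}-3,5-dimethoxyphenyl)prop-2-enoate | COc1ccc(C(=O)[C@H](C)Oc2c(OC)cc(/C=C/C(=O)OC)cc2OC)cc1OC
F5 | step 3 | methyl (E)-3-(4-{[(1R,2S)-1-(3,4-dimethoxyphenyl)-1-hydroxypropan-2-yl]oxy}-3,5-dimethoxyphenyl)prop-2-enoate | COc1ccc([C@@H](O)[C@H](C)Oc2c(OC)cc(/C=C/C(=O)OC)cc2OC)cc1OC
F6 | step 2 | methyl (R)-2-(trifluoromethylsulfonyloxy)propanoate | C[C@@H](OS(=O)(=O)C(F)(F)F)C(=O)OC
F0 | step 1 | none | none
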